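The electrophile left over in a reading counts survivors, and two such readings show how fast a survivor is lost.

| flask | electrophile | nucleophile | remark | time |
|---|---|---|---|---|
| north | 0.020 M (fed, over 25 min) | 0.020 M | run made earlier; the fed solution adds 0.25 times the starting volume |  |
| south | 0.020 M (fed, over 25 min) | 0.11 M | run made earlier; the fed solution adds 0.25 times the starting volume |  |
| Thursday's | 0.020 M (fed, over 25 min) | 0.0720 M | the fed solution adds 0.25 times the starting volume | 6.0 h |
| Saturday's | 0.020 M (fed, over 25 min) | 0.140 M | the fed solution adds 0.25 times the starting volume | 6.0 h |
| Tuesday's | 0.020 M (fed, over 25 min) | 0.0360 M | the fed solution adds 0.25 times the starting volume | 6.0 h |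

| run | time / h | electrophile / % | target / % |
|---|---|---|---|
| north | 1.00 | 96.2 | 3.6 |
| north | 2.00 | 91.6 | 8.5 |
| north | 3.00 | 87.7 | 11.2 |
| north | 4.00 | 82.7 | 12.7 |
| south | 1.00 | 78.9 | 19.3 |
| south | 2.00 | 59.2 | 33.7 |
| south | 3.00 | 45.7 | 46.0 |
| south | 4.00 | 35.4 | 54.2 |

(standard deviation of a reading: 1 percentage point)

- for target the crystals are counted in
- charges are per starting volume, the dose included; the dosed solution carries all of it
- as a solid, counted per litre of solution: crystals
- steps that have been proposed: electrophile + nucleophile -> acid set free + target; crystals <-> target; nucleophile + acid set free <-> protonated nucleophile; target <-> isomer of the product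

- part of the electrophile that has reacted at the end, Thursday's
- part of the electrophile that has reacted at the end, Saturday's
- part of the electrophile that has reacted at the end, Tuesday's
- what raising the concentration of nucleophile from its lowest to its highest value here does to the part of the electrophile that has reacted (changes below 5 percentage points count as none) (no change / it falls / it rises)

1. First way, south run. Between 1.00 h and 4.00 h the electrophile falls from 78.9 % to 35.4 %, so each molecule is lost at 0.267 h⁻¹. The feed dilutes the charges. The proposed steps let the acid set free take a second nucleophile, so each electrophile reacted is counted as costing two. That puts the mean [nucleophile] of this window at 0.0743 M. Dividing gives 3.60 M⁻¹ h⁻¹: the meeting constant, the hourly loss of an electrophile molecule per molar of free nucleophile (the second-order rate constant).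

2. Second way, north run. The same reckoning gives 0.0504 h⁻¹ at a mean [nucleophile] of 0.0126 M, a factor of 5.90 lower, and so 3.99 M⁻¹ h⁻¹. The scatter of the readings makes this north value uncertain by 0.421 M⁻¹ h⁻¹, and the gap of 0.390 M⁻¹ h⁻¹ is smaller. The two ways agree, and the south value, uncertain by 0.139 M⁻¹ h⁻¹, is the tighter, so it is carried.

3. This reckoning. Electrophile entering at mid-feed has 5.79 h of contact, and its survival is exp(−meeting constant × [nucleophile] × contact). A first pass with the diluted charge gives the share reacted. The mean nucleophile loss is then the midpoint between none and the end value, and a second pass gives 62.0 % reacted on Thursday's, 86.9 % on Saturday's and 36.2 % on Tuesday's.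

4. The forecast. It gives 61 % for Thursday's, 85 % for Saturday's and 37 % for Tuesday's, with the trend it rises, and it reasons: “The released acid probably ties up a second nucleophile”. This reckoning stands above it on Saturday's. Both draw on the same runs, so their closeness is no check.

The flask gives 61.9 % on Thursday's, 86.2 % on Saturday's and 37.2 % on Tuesday's. With more nucleophile, it rises, by 49 percentage points, so the forecast stands. For the forecast to fail on Saturday's, a run would have to part from this flask; with all else held, the flask's own answer has moved by 5 points from 86.2 % with its nucleophile at 0.120 M or 0.169 M. Saturday's free nucleophile ends at 75.4 % of its charge. The midpoint, 0.0982 M, with the meeting constant 3.60 M⁻¹ h⁻¹ over 5.79 h, leaves 12.9 % electrophile, against 14 % in the flask.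

    electrophile + nucleophile → acid set free + target (k = 0.0610 M⁻¹ min⁻¹)
    crystals ⇌ target, rate k2*(cs2 - [target]) while solid is left; crystals form when [target] > cs2 (solubility = 3.10 mM, k = 0.0220 min⁻¹)
    nucleophile + acid set free ⇌ protonated nucleophile, settled at all times (K = 10000 M⁻¹)
    target ⇌ isomer of the product (K = 0.390, k = 0.00600 min⁻¹)

Saturday's flask read at 1.5 h has 1.29 h of contact, and the same two passes with the meeting constant give 38.7 % reacted. The computed flask stands at 39.4 %.

The readings come from a simulation for substances that don't exist; noise was put on by code.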